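**Plan**

1. Hardest feature: the central furo[2,3-b]pyran-4-one (rings C and D), whose C2 carries two aryloxy oxygens. It is flanked by two dimethylpyran rings of fixed regiochemistry, one saturated (ring E on ring A) and one unsaturated (ring F on ring B).
2. Retrosynthesis: after the 5-O-methyl ether, three core bonds are cut at once: C3–C1′, C2–O(furan) and C2–O1(pyranone). This gives chromene-quinone 12 and the open-chain o-hydroxyaroyl ketene dithioacetal 6, whose C(SMe)2 carbon (from CS2) becomes C2.
3. Enabling feature: in ring B the furan oxygen (on C2′) and the free OH (on C5′) are para, so rings B/D are a 5-hydroxybenzofuran, the retron of a quinone [3+2] annulation. The ring-F oxygen on C4′ is para to C1′ and steers the attack. C2 has the oxidation level of CO2/CS2.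
4. Forward: ring E comes from a prenal [3+3] annulation on acetophenone 1, then hydrogenation. Ring F comes from the same annulation on cyclohexane-1,3-dione, whose carbocycle becomes ring B (aromatisation, para-oxidation). Rings D and C then close in that order in the key step, and O-demethylation ends the route.
5. The chroman/chromene difference is settled by convergence (hydrogenation before the union). The angular A/C fusion is settled by the methyl ether on the other ortho oxygen.
6. Stereochemistry: the target has no stereocentre, so nothing has to be set.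

Key step: step 7

Assumption: the SMILES holds no stereocentre and no open-chain C=C, so formosanatin D is achiral and "single enantiomer" calls for no action.

Numbering: isoflavonoid numbering is used for the core (ring A C5–C8, ring C O1/C2/C3/C4, ring B C1′–C6′, ring D = furan C2–O–C2′). Ring E is the saturated pyran on O7/C8. Ring F is the 2H-pyran on O4′/C3′. The fragments use chromene numbering.

**Route**

Step 1
Reactants: 1 2′,4′-dihydroxy-6′-methoxyacetophenone; 2 3-methylbut-2-enal (prenal)
Product: 3 1-(5-hydroxy-7-methoxy-2,2-dimethyl-2H-chromen-6-yl)ethan-1-one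
Conditions: 2 (2 equiv), ethylenediammonium diacetate (EDDA, 20 mol %), xylene, 140 °C
Reagents that add atoms: none
Why: Formal [3+3] chromene annulation (Knoevenagel-type C-alkylation, dehydration to an o-quinone methide, oxa-6π electrocyclisation), which should occur at the ring carbon flanked by both OH groups and close on the non-chelated 4-OH, because the 2-OH stays locked in the hydrogen bond to the acetyl group; no stereocentre is formed.

Step 2
Reactants: 3 1-(5-hydroxy-7-methoxy-2,2-dimethyl-2H-chromen-6-yl)ethan-1-one
Product: 4 1-(5-hydroxy-7-methoxy-2,2-dimethylchroman-6-yl)ethan-1-one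
Conditions: H2 (1 atm), 10 % Pd/C, EtOAc, rt
Reagents that add atoms: none
Why: Catalytic hydrogenation of the styrene-type C3=C4 bond, under which the chelated aryl ketone and the aryl ethers are inert, fixes ring E as the saturated pyran before the second, unsaturated pyran enters the molecule.

Step 3
Reactants: 4 1-(5-hydroxy-7-methoxy-2,2-dimethylchroman-6-yl)ethan-1-one; 5 carbon disulfide
Product: 6 1-(5-hydroxy-7-methoxy-2,2-dimethylchroman-6-yl)-3,3-bis(methylsulfanyl)prop-2-en-1-one
Conditions: NaH (3.1 equiv), THF, 0 °C; CS2 (1.1 equiv), 0 °C to rt; MeI (2.05 equiv), 0 °C; 1 M HCl work-up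
Reagents that add atoms: iodomethane, CI
Why: Standard α-oxo ketene dithioacetal synthesis (enolate addition to CS2, double S-methylation), known for o-hydroxyacetophenones, in which the soft dithiolate is methylated much faster than the hard chelated phenoxide and the low temperature holds back closure to the chromone.

Step 4
Reactants: 7 cyclohexane-1,3-dione; 2 3-methylbut-2-enal (prenal)
Product: 8 2,2-dimethyl-7,8-dihydro-2H-chromen-5(6H)-one
Conditions: EDDA (10 mol %), CH2Cl2, rt
Reagents that add atoms: none
Why: Knoevenagel condensation followed by oxa-6π electrocyclisation of the 1-oxatriene (formal [3+3] annulation of 1,3-diones and enals) builds ring F in one operation from two bulk chemicals.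

Step 5
Reactants: 8 2,2-dimethyl-7,8-dihydro-2H-chromen-5(6H)-one
Product: 11 2,2-dimethyl-2H-chromen-5-ol, via phenylselanyl ketone 9 (not isolated), via selenoxide 10 (not isolated)
Conditions: LDA (1.15 equiv), THF, −78 °C; PhSeCl (1.1 equiv), −78 °C; aqueous work-up; mCPBA (1.0 equiv), CH2Cl2, −40 °C to rt
Reagents that add atoms: none
Why: Kinetic α′-deprotonation of the vinylogous ester at C6, selenenylation, oxidation and selenoxide syn-elimination give a cross-conjugated dienone that tautomerises to the phenol, a sequence known for pyran-fused cyclohexenones; the transient C6 (and Se) stereocentres are racemic and vanish in the same step.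

Step 6
Reactants: 11 2,2-dimethyl-2H-chromen-5-ol
Product: 12 2,2-dimethyl-2H-chromene-5,8-dione
Conditions: (KSO3)2NO (2.5 equiv), KH2PO4 buffer, acetone–H2O, 0 °C to rt
Reagents that add atoms: potassium nitrosodisulfonate (Fremy's salt), [K+].[K+].[O]N(S(=O)(=O)[O-])S(=O)(=O)[O-]
Why: Teuber oxidation, in which the phenoxyl radical is trapped by a second nitroxide at the free para position C8 and loss of imidodisulfonate gives the p-quinone, while the mild radical oxidant should leave the chromene double bond alone.

Step 7
Reactants: 6 1-(5-hydroxy-7-methoxy-2,2-dimethylchroman-6-yl)-3,3-bis(methylsulfanyl)prop-2-en-1-one; 12 2,2-dimethyl-2H-chromene-5,8-dione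
Product: 15 5-O-methylformosanatin D, via hydroquinone adduct 13 (not isolated), via methylsulfanylbenzofuran 14 (not isolated)
Conditions: 12 (1.5 equiv), CuBr2 (10 mol %), BF3·OEt2 (30 mol %), MeCN, rt, slow Ar purge; then DBU (4 equiv), 60 °C
Reagents that add atoms: none
Why: Proposed new method: the Lewis acid activates quinone 12 and the nucleophilic α-carbon of the push–pull ketene dithioacetal 6 adds to C6, giving after tautomerisation hydroquinone 13, whose C5–OH captures the bis(methylsulfanyl) carbon and expels MeSH to give benzofuran 14; DBU then sends the only free A-ring phenol onto the same carbon (now C2 of a 3-aroyl-2-methylsulfanylbenzofuran, a vinylogous thioester) and the second MeSH leaves, so that the one CS2-derived carbon ends up bearing both ring oxygens. The closest known reaction types are the CuBr2/BF3-cocatalysed formal [3+2] annulation of α-oxo ketene dithioacetals and p-quinones to 3-acyl-2-alkylsulfanyl-5-hydroxybenzofurans and the closure of o-hydroxyaroyl ketene dithioacetals to 2-methylsulfanylchromones; new are their merger on one linchpin carbon and the displacement at C2 of the benzofuran. Ring D (furan) closes in a 5-exo-trig sense on the C=S+ bond of the thionium form of the ketene dithioacetal followed by elimination, and ring C (γ-pyranone) closes by 6-endo-trig oxa-Michael addition–elimination. No stereocentre is formed. The step needs regioselectivity at the quinone: O1 donates through C8a=C4a into C5=O (vinylogous ester), so C8=O is the stronger acceptor and its β-carbon C6 is attacked, in line with the known bias of 2-alkoxy-1,4-benzoquinones to take nucleophiles para to the alkoxy-bearing carbon, and Cu(II) held between O1 and C8=O would reinforce it, while C4a and C8a are blocked. The angular A/C fusion is secured because O7 of the chroman is methylated, so only the C5–OH next to the benzylic CH2 can close ring C.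

Step 8
Reactants: 15 5-O-methylformosanatin D
Product: 16 formosanatin D
Conditions: BCl3 (3 equiv, 1 M in CH2Cl2), CH2Cl2, −78 to −20 °C; then H2O
Reagents that add atoms: none
Why: Chelation-directed demethylation of a 5-methoxychromone, in which BCl3 bridges C4=O and the peri methoxy oxygen so that chloride cleaves only this methyl ether at low temperature, whereas the tertiary ring ethers of rings E and F have no neighbouring carbonyl group and should stay closed.

**Compound list**

1 | 2′,4′-dihydroxy-6′-methoxyacetophenone | CC(=O)c1c(O)cc(O)cc1OC | starting material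
2 | 3-methylbut-2-enal (prenal) | CC(C)=CC=O | starting material
3 | 1-(5-hydroxy-7-methoxy-2,2-dimethyl-2H-chromen-6-yl)ethan-1-one | CC(=O)c1c(OC)cc2OC(C)(C)C=Cc2c1O | intermediate
4 | 1-(5-hydroxy-7-methoxy-2,2-dimethylchroman-6-yl)ethan-1-one | CC(=O)c1c(OC)cc2OC(C)(C)CCc2c1O | intermediate
5 | carbon disulfide | S=C=S | starting material
6 | 1-(5-hydroxy-7-methoxy-2,2-dimethylchroman-6-yl)-3,3-bis(methylsulfanyl)prop-2-en-1-one | CSC(SC)=CC(=O)c1c(OC)cc2OC(C)(C)CCc2c1O | intermediate
7 | cyclohexane-1,3-dione | O=C1CCCC(=O)C1 | starting material
8 | 2,2-dimethyl-7,8-dihydro-2H-chromen-5(6H)-one | CC1(C)C=CC2=C(CCCC2=O)O1 | intermediate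
9 | 2,2-dimethyl-6-(phenylselanyl)-7,8-dihydro-2H-chromen-5(6H)-one (racemic, not isolated) | CC1(C)C=CC2=C(CCC([Se]c3ccccc3)C2=O)O1 | intermediate
10 | 2,2-dimethyl-6-(phenylseleninyl)-7,8-dihydro-2H-chromen-5(6H)-one (racemic diastereomer mixture, not isolated) | CC1(C)C=CC2=C(CCC([Se](=O)c3ccccc3)C2=O)O1 | intermediate
11 | 2,2-dimethyl-2H-chromen-5-ol | CC1(C)C=Cc2c(O)cccc2O1 | intermediate
12 | 2,2-dimethyl-2H-chromene-5,8-dione | CC1(C)C=CC2=C(O1)C(=O)C=CC2=O | intermediate
13 | 2-(5,8-dihydroxy-2,2-dimethyl-2H-chromen-6-yl)-1-(5-hydroxy-7-methoxy-2,2-dimethylchroman-6-yl)-3,3-bis(methylsulfanyl)prop-2-en-1-one (not isolated) | CSC(SC)=C(C(=O)c1c(OC)cc2OC(C)(C)CCc2c1O)c1cc(O)c2OC(C)(C)C=Cc2c1O | intermediate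
14 | (5-hydroxy-7-methoxy-2,2-dimethylchroman-6-yl)[5-hydroxy-2-(methylsulfanyl)benzofuran-3-yl]methanone carrying a 2,2-dimethyl-2H-pyran fused through its O to benzofuran C6 and through its C4 to benzofuran C7 (not isolated) | CSc1oc2c3C=CC(C)(C)Oc3c(O)cc2c1C(=O)c1c(OC)cc2OC(C)(C)CCc2c1O | intermediate
15 | 5-O-methylformosanatin D (target with OMe in place of the chelated 5-OH) | CC1(C)C=Cc2c(c(O)cc3c2oc2oc4c5c(cc(OC)c4c(=O)c23)OC(C)(C)CC5)O1 | intermediate
16 | formosanatin D (achiral) | CC1(C)C=Cc2c(c(O)cc3c2oc2oc4c5c(cc(O)c4c(=O)c23)OC(C)(C)CC5)O1 | target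

**Step count**

Total step count: 8.
Longest linear sequence: 5 steps (1, 2, 3, 7, 8 or 4, 5, 6, 7, 8).

**Steps most likely to fail**

1. Step 7 (bears the label).
 - What may go wrong: conjugate addition may also take place at C7 of the quinone. The liberated methanethiol may consume quinone by thia-Michael addition. 6 may close early to the less nucleophilic chromone. The second ring closure may stall at the benzofuran stage.
 - Fallback (known chemistry, sets out from 6 and 12, comes back at 15): the cascade is given up for three separate known operations with a better leaving group. 6 and 12 are joined under the CuBr2/BF3·OEt2 conditions alone, and methylsulfanylbenzofuran 14 is isolated and freed from any regioisomer. The sulfide is oxidised with one equivalent of mCPBA at −78 °C, where sulfur reacts much faster than the chromene double bond, to the racemic 2-methylsulfinylbenzofuran F1. K2CO3 in DMF at rt then lets the phenoxide displace the sulfinyl group by addition–elimination at the β-sulfinyl enone, which gives 15.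

2. Step 8.
 - What may go wrong: the Lewis acid, or the HCl formed from the free phenol, may ionise the allylic tertiary C–O bond of ring F or add across its double bond before the chelated methyl ether is cleaved.
 - Fallback (sets out from 4, comes back at 16): the methyl ether is exchanged for an allyl ether before the acid-sensitive ring F enters.
   - 4 is demethylated with BCl3 (no chromene present) to 1-(5,7-dihydroxy-2,2-dimethylchroman-6-yl)ethan-1-one F2.
   - Allyl bromide/K2CO3 in acetone alkylates the less hindered 7-OH, while the 5-OH between the acetyl group and the benzylic CH2 takes over the chelate. This gives 1-(7-allyloxy-5-hydroxy-2,2-dimethylchroman-6-yl)ethan-1-one F3.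
   - NaH/CS2/MeI as in step 3 gives the allyl-bearing ketene dithioacetal F4.
   - The union with 12 under the conditions of step 7 passes through the allyl-bearing hydroquinone adduct F5 and the allyl-bearing methylsulfanylbenzofuran F6 and gives 5-O-allylformosanatin D F7.
   - Pd(PPh3)4/morpholine in THF at rt (Tsuji–Trost deallylation) removes the allyl group under neutral conditions and gives 16.

3. Step 6.
 - What may go wrong: the radical oxidation may be unselective (ortho-oxidation, attack on the chromene double bond), and the alkoxy-vinyl-quinone may decay during the aqueous reaction and isolation.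
 - Fallback (sets out from 11, comes back at 12): a two-electron oxidative dearomatisation in a non-aqueous medium replaces the radical oxidation. PhI(OAc)2 (2.2 equiv) in MeOH at 0 °C converts 11 by way of 8-methoxy-2,2-dimethyl-2H-chromen-5-ol F8 into the storable quinone monoketal 8,8-dimethoxy-2,2-dimethyl-2H-chromen-5(8H)-one F9. This is hydrolysed with aqueous oxalic acid on silica gel in CH2Cl2 just before use to give 12.

**Further compounds**

F1 | step 7 | (5-hydroxy-7-methoxy-2,2-dimethylchroman-6-yl)[5-hydroxy-2-(methylsulfinyl)benzofuran-3-yl]methanone with the 6,7-fused 2,2-dimethyl-2H-pyran (racemic at sulfur) | CS(=O)c1oc2c3C=CC(C)(C)Oc3c(O)cc2c1C(=O)c1c(OC)cc2OC(C)(C)CCc2c1O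
F2 | step 8 | 1-(5,7-dihydroxy-2,2-dimethylchroman-6-yl)ethan-1-one | CC(=O)c1c(O)cc2OC(C)(C)CCc2c1O
F3 | step 8 | 1-(7-allyloxy-5-hydroxy-2,2-dimethylchroman-6-yl)ethan-1-one | CC(=O)c1c(OCC=C)cc2OC(C)(C)CCc2c1O
F4 | step 8 | 1-(7-allyloxy-5-hydroxy-2,2-dimethylchroman-6-yl)-3,3-bis(methylsulfanyl)prop-2-en-1-one | CSC(SC)=CC(=O)c1c(OCC=C)cc2OC(C)(C)CCc2c1O
F5 | step 8 | allyl-bearing hydroquinone adduct (7-allyloxy analogue of 13) | CSC(SC)=C(C(=O)c1c(OCC=C)cc2OC(C)(C)CCc2c1O)c1cc(O)c2OC(C)(C)C=Cc2c1O
F6 | step 8 | allyl-bearing methylsulfanylbenzofuran (7-allyloxy analogue of 14) | CSc1oc2c3C=CC(C)(C)Oc3c(O)cc2c1C(=O)c1c(OCC=C)cc2OC(C)(C)CCc2c1O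
F7 | step 8 | 5-O-allylformosanatin D | CC1(C)C=Cc2c(c(O)cc3c2oc2oc4c5c(cc(OCC=C)c4c(=O)c23)OC(C)(C)CC5)O1
F8 | step 6 | 8-methoxy-2,2-dimethyl-2H-chromen-5-ol | COc1ccc(O)c2C=CC(C)(C)Oc12
F9 | step 6 | 8,8-dimethoxy-2,2-dimethyl-2H-chromen-5(8H)-one | CC1(C)C=CC2=C(O1)C(OC)(OC)C=CC2=O
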